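## Structural features

Atrovirinone is built from two six-membered carbocycles joined by one ether oxygen. Ring A is a methyl benzoate whose ester carbon C1' lies between a hydroxyl at C2' and the ether oxygen at C6', with a second hydroxyl at C4'. Ring B is a fully substituted 1,4-benzoquinone: aryloxy at C1, methoxy at C2, carbonyls at C3 and C6, and two adjacent 3-methylbut-2-enyl (prenyl) chains at C4 and C5. There is no stereocentre and no stereogenic double bond, since both alkene termini are gem-dimethyl, so the problems are regiochemistry and chemoselectivity only. The 2-aryloxy-3-methoxyquinone is a vinylogous ester at both oxygens and exchanges its aryloxide with alkoxide or amine nucleophiles, and an ortho-prenylquinone cyclises to a chromenol in base. The trisubstituted alkenes do not tolerate hydrogenation, bromine radicals or strong acid, and the free resorcinol ring A is sensitive to electrophiles and oxidants. The real difficulty is the hexasubstituted ring B, which carries four oxygen functions of three kinds in a fixed order next to two contiguous prenyl groups, together with an ether bridge between two doubly ortho-substituted carbons. The key step exploits the fact that each prenyl group is C(ring B)–CH2–CH=C(CH3)2: in the aromatic, hydroquinone dimethyl ether form of ring B the CH2 carbons on C4 and C5 are benzylic, can originate from the two methyl groups of 2,3-dimethylhydroquinone, and can each be joined to a 2-methylpropenyl unit without any allyl species that could transpose.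

## Logic of the disconnections

16 to 15: the two carbonyl groups at C3 and C6 of ring B are traced back to aryl methyl ethers. The quinone is the most nucleophile- and base-sensitive part, so it is unmasked last. C3 and C6 are the only para-related oxygen pair of ring B, so the oxidation can only give the para-quinone with the C2 methoxy retained. The forward step must oxidise ring B in preference to the free ring A phenols and the alkenes.

15 to 14: the two O–H bonds of ring A are traced back to O–acetyl bonds. The acetates are removed while ring B is still an inert arene, because methoxide could not be used once the quinone exists. The demand is only that the methyl ester survives, which it does in methanol.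

14 to 12 and 13: the two CH2–CH(sp2) bonds of the prenyl chains are cut. This removes both side chains in one operation and leads to a symmetric-looking ortho bis(bromomethyl) arene and a commercial alkenyl partner. The forward step must couple twice at sp3 carbon faster than the ortho bis(halomethyl) unit is reduced or homocoupled, and must leave two aryl acetates untouched.

12 to 11: the two benzylic C–Br bonds are cut back to C–H. The two aryl methyl groups are the only benzylic hydrogens, ring B has no ring hydrogen, and ring A is deactivated as its diacetate. The demand is that radical substitution wins over ionic attack on the electron-rich ring B.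

11 to 9 (through 10): the acetates are exchanged for benzyl ethers. Ethers are required while ring B is reduced and methylated under basic conditions, but they cannot pass through the radical bromination, so the switch is placed here, before any alkene is present, and hydrogenolysis is therefore allowed.

9 to 7 (through 8): the O–CH3 bonds at C3 and C6 are cut and ring B is returned to the quinone oxidation level. At that level the ring is an electrophile and the hindered C–O bonds can be made by substitution, not by metal-mediated arylation. The demand is that ring A carries no free hydroxyl during methylation.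

7 to 4 and 6: the C1–O(aryl) bond is cut. An addition–elimination at a halogenated quinone carbon forms an ether between two crowded carbons that would be hard to make by Ullmann-type chemistry. The demand is a ring A partner with exactly one free phenol, the one next to the ester.

6 to 5: two O–benzyl bonds are cut. The hydroxyl that must stay free is the one hydrogen-bonded to the ester carbonyl, so selectivity comes from the substrate.

4 to 3: the C2–OCH3 bond is cut. Methoxide is introduced first because, after the aryloxide is in place, methoxide would expel it again. The first substitution also deactivates the ring toward a second.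

3 to 1: the two C–Br bonds are cut and the oxidation level is lowered to the commercial hydroquinone. Its two methyl groups become the benzylic carbons of the prenyl chains and its two free ring positions become C1 and C2.

## Other disconnections considered

Alternative 1: ring A is cut at C1'–C2' and C5'–C6'. In the forward direction the bis(silyloxy) diene 1-methoxy-1,3-bis(trimethylsilyloxy)buta-1,3-diene A2 would add across the triple bond of methyl 3-[2,3,6-trimethoxy-4,5-bis(3-methylbut-2-enyl)phenoxy]prop-2-ynoate A1. Loss of methanol and desilylation would then give methyl 2,4-dihydroxy-6-[2,3,6-trimethoxy-4,5-bis(3-methylbut-2-enyl)phenoxy]benzoate A3.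
- In its favour: the polarity of both partners fixes the regiochemistry, and ring A appears with both hydroxyls free, so no protecting group is needed on ring A. On that point it is better than the chosen plan.
- Equal: A3 is the same compound as 15, so the endgame is identical.
- Against: A1 must be made from 2,3,6-trimethoxy-4,5-bis(3-methylbut-2-enyl)phenol A4. This hexasubstituted phenol already contains the two contiguous prenyl groups and four differentiated oxygens, so the hardest part of the problem is moved, not solved. The aryl ynol ether ester A1 is hydrolytically labile and needs several operations from a hindered phenol, and the cycloaddition needs heating in the presence of two ene-capable prenyl groups.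
- Overall: mechanistically elegant, but likely longer than the chosen plan once A4 is counted.

Alternative 2: the C4–CH2 and C5–CH2 bonds are cut. Heating methyl 2-{2-methoxy-3,6-bis[(2-methylbut-3-en-2-yl)oxy]phenoxy}-4,6-bis(methoxymethoxy)benzoate A5 would trigger two aromatic Claisen rearrangements. Each goes to the only free ortho position with allyl inversion and would give methyl 2-[2,5-dihydroxy-6-methoxy-3,4-bis(3-methylbut-2-enyl)phenoxy]-4,6-bis(methoxymethoxy)benzoate A6.
- In its favour: no transition metal and full atom economy. A6 is already at the hydroquinone level, so the quinone would come from a mild oxidation with no oxidative demethylation. On that point it is better than the chosen plan.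
- Equal: regiochemical certainty. Each ether has a single open ortho carbon, and in the chosen plan the position is fixed by the methyl groups of 1.
- Against: two tertiary allyl ethers must be installed on crowded phenolic oxygens, which costs extra steps. After the first shift an ortho-prenylphenol sits next to a hot, ionisable tertiary ether, so chroman formation and loss of the second allyl unit by elimination compete. The acetal groups of ring A must finally be removed with acid in the presence of ortho-prenyl phenol or quinone functions.
- Overall: comparable or somewhat shorter on paper, but less dependable than two benzylic couplings on a fully blocked arene.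

Alternative 3: the O–C6' and C1'–carboxyl bonds are cut. CsF would convert 3,5-bis(methoxymethoxy)-2-(trimethylsilyl)phenyl trifluoromethanesulfonate A7 into 3,5-bis(methoxymethoxy)benzyne A8. The potassium salt of A4 would add at the aryne carbon remote from the flanking alkoxy group, and the aryl anion would be trapped by CO2 and then MeI to give methyl 2,4-bis(methoxymethoxy)-6-[2,3,6-trimethoxy-4,5-bis(3-methylbut-2-enyl)phenoxy]benzoate A9.
- In its favour: the hindered ether and the ester are set in one convergent operation with a regiochemistry predicted by aryne distortion. On convergence it is better than the chosen plan.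
- Equal: the final oxidative demethylation is shared.
- Against: it again depends on A4, and A7 needs its own multistep preparation. Protonation of the aryl anion by any proton source competes with carboxylation, and CO2 reversibly carbonates the phenoxide. The acetal groups of A9 must be cleaved with acid in the presence of two prenyl groups.
- Overall: two fragment syntheses make it longer than the chosen linear sequence, which needs only one protected ring A building block.

Key step: step 8

Remark on the chemistry: ring B is numbered from the aryloxy carbon (C1) through the methoxy carbon (C2), so C3 and C6 are the quinone carbonyls and C4 and C5 carry the prenyl chains; primed numbers belong to ring A. Two operations run on a crude, unpurified intermediate are counted as one step.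

## Steps

Step 1
Reactants: 1 2,3-dimethylhydroquinone
Product: 3 2,3-dibromo-5,6-dimethyl-1,4-benzoquinone, via 2,3-dibromo-5,6-dimethylhydroquinone 2 (not isolated)
Conditions: Br2 (3.1 equiv), AcOH, 20 → 50 °C
Reagents that add atoms: bromine, BrBr
Why: Electrophilic aromatic bromination of the two free positions of the strongly activated hydroquinone gives 2, which the third equivalent of bromine oxidises to the quinone; no other ring position is free, so the ionic conditions cannot over-brominate.

Step 2
Reactants: 3 2,3-dibromo-5,6-dimethyl-1,4-benzoquinone
Product: 4 2-bromo-3-methoxy-5,6-dimethyl-1,4-benzoquinone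
Conditions: NaOMe (1.0 equiv), MeOH/THF, −20 → 0 °C
Reagents that add atoms: sodium methoxide, [Na+].[O-]C
Why: Addition–elimination (vinylogous acyl substitution) at a bromine-bearing quinone carbon; the new methoxy group makes the product a vinylogous ester whose remaining C–Br carbon is far less electrophilic, so one equivalent of methoxide in the cold should stop at monosubstitution.

Step 3
Reactants: 5 methyl 2,4,6-trihydroxybenzoate
Product: 6 methyl 2,4-bis(benzyloxy)-6-hydroxybenzoate
Conditions: BnBr (2.1 equiv), K2CO3, acetone, reflux
Reagents that add atoms: benzyl bromide, BrCc1ccccc1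
Why: Williamson etherification; the 4-hydroxyl and one ortho hydroxyl are alkylated, while the last hydroxyl is held in a hydrogen bond to the ester carbonyl, is the least nucleophilic, and should stay free with two equivalents of halide.

Step 4
Reactants: 4 2-bromo-3-methoxy-5,6-dimethyl-1,4-benzoquinone; 6 methyl 2,4-bis(benzyloxy)-6-hydroxybenzoate
Product: 7 methyl 2,4-bis(benzyloxy)-6-[(2-methoxy-4,5-dimethyl-3,6-dioxocyclohexa-1,4-dien-1-yl)oxy]benzoate
Conditions: K2CO3, DMF, 0 °C → rt, N2
Reagents that add atoms: none
Why: Addition–elimination of the phenoxide of 6 at the bromine-bearing carbon of 4 with loss of bromide; attack at the methoxy carbon is unproductive because the aryloxide is the better leaving group there, so the mixed aryloxy methoxy quinone should form.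

Step 5
Reactants: 7 methyl 2,4-bis(benzyloxy)-6-[(2-methoxy-4,5-dimethyl-3,6-dioxocyclohexa-1,4-dien-1-yl)oxy]benzoate
Product: 9 methyl 2,4-bis(benzyloxy)-6-(2,3,6-trimethoxy-4,5-dimethylphenoxy)benzoate, via ring-B hydroquinone 8 (not isolated)
Conditions: Na2S2O4, THF/H2O, rt; then MeI, K2CO3, DMF, rt → 40 °C, N2
Reagents that add atoms: iodomethane, CI
Why: Dithionite reduces the quinone to the air-sensitive hydroquinone 8, whose two phenoxides are O-methylated (Williamson) under nitrogen; the benzyl ethers and the hindered methyl ester are inert, and ring A has no free hydroxyl to be methylated.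

Step 6
Reactants: 9 methyl 2,4-bis(benzyloxy)-6-(2,3,6-trimethoxy-4,5-dimethylphenoxy)benzoate
Product: 11 methyl 2,4-diacetoxy-6-(2,3,6-trimethoxy-4,5-dimethylphenoxy)benzoate, via debenzylated resorcinol 10 (not isolated)
Conditions: H2 (1 atm), Pd/C, EtOAc/MeOH, rt; filter, concentrate; then Ac2O, pyridine, DMAP (cat.), rt
Reagents that add atoms: acetic anhydride, CC(=O)OC(C)=O
Why: Hydrogenolysis of the two benzyl ethers, done before any alkene is present, followed by acetylation of the crude resorcinol; this turns ring A from an electron-rich bis-ether into a deactivated diacetate that can pass through radical bromination.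

Step 7
Reactants: 11 methyl 2,4-diacetoxy-6-(2,3,6-trimethoxy-4,5-dimethylphenoxy)benzoate
Product: 12 methyl 2,4-diacetoxy-6-[3,4-bis(bromomethyl)-2,5,6-trimethoxyphenoxy]benzoate
Conditions: NBS (2.1 equiv), AIBN (cat.), PhCF3, 80 °C
Reagents that add atoms: N-bromosuccinimide, O=C1CCC(=O)N1Br
Why: Wohl–Ziegler bromination by hydrogen abstraction at the two aryl methyl groups, the only benzylic C–H bonds; ring B has no ring hydrogen, the acetylated ring A is too electron-poor for ionic ring bromination, and the stoichiometry limits geminal dibromination.

Step 8
Reactants: 12 methyl 2,4-diacetoxy-6-[3,4-bis(bromomethyl)-2,5,6-trimethoxyphenoxy]benzoate; 13 2-methylprop-1-enylboronic acid pinacol ester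
Product: 14 methyl 2,4-diacetoxy-6-[2,3,6-trimethoxy-4,5-bis(3-methylbut-2-enyl)phenoxy]benzoate
Conditions: 13 (3 equiv), PdCl2(dppf) (8 mol %), K3PO4 (anhydrous, powdered, 4.5 equiv), THF, 65 °C, Ar
Reagents that add atoms: none
Why: Suzuki–Miyaura coupling of benzylic bromides with an alkenylboronic ester, a known reaction type. PdCl2(dppf) is reduced in the flask to zerovalent palladium by a small part of 13; oxidative addition into a benzylic C–Br bond of 12 gives a benzylpalladium bromide, the phosphate-activated boronate transfers the 2-methylpropenyl group to palladium, and reductive elimination, helped by the wide bite angle of dppf, forms the CH2–CH(sp2) bond; the cycle then repeats at the second bromide. No ring is closed and no stereocentre is created, and the gem-dimethyl terminus removes any question of alkene geometry. The benzylpalladium intermediate cannot undergo beta-hydride elimination because its beta carbons are fully substituted ring carbons. Linear prenyl connectivity is fixed because the nucleophile is vinylic and the electrophile benzylic, so no allylmetal species that could transpose is ever formed. The selectivity needed is chemoselectivity: cross-coupling must be faster than palladium-induced 1,4-debromination of the ortho bis(bromomethyl) unit to an ortho-quinodimethane and faster than benzylic homocoupling, which an excess of 13, the chelating ligand and a moderate temperature favour. Anhydrous phosphate keeps the aryl acetates and the methyl ester intact, and neither ring has a C–halogen or reactive C–H bond that could compete.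

Step 9
Reactants: 14 methyl 2,4-diacetoxy-6-[2,3,6-trimethoxy-4,5-bis(3-methylbut-2-enyl)phenoxy]benzoate
Product: 15 methyl 2,4-dihydroxy-6-[2,3,6-trimethoxy-4,5-bis(3-methylbut-2-enyl)phenoxy]benzoate
Conditions: K2CO3 (2.5 equiv), MeOH, 0 °C → rt; aq. NH4Cl
Reagents that add atoms: none
Why: Base-mediated transesterification of the two aryl acetates to methanol; exchange at the methyl ester is degenerate, and ring B is still an unreactive arene, which is why the acetates are removed before the quinone exists.

Step 10
Reactants: 15 methyl 2,4-dihydroxy-6-[2,3,6-trimethoxy-4,5-bis(3-methylbut-2-enyl)phenoxy]benzoate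
Product: 16 atrovirinone, methyl 2,4-dihydroxy-6-{[2-methoxy-4,5-bis(3-methylbut-2-enyl)-3,6-dioxocyclohexa-1,4-dien-1-yl]oxy}benzoate
Conditions: (NH4)2Ce(NO3)6 (2.5 equiv), MeCN/H2O, 0 °C, 15 min
Reagents that add atoms: water, O
Why: Oxidative demethylation by tetravalent cerium: two one-electron oxidations of the electron-rich ring B, addition of water at C3 and C6 (the only para-related oxygen pair) and loss of two molecules of methanol give the para-quinone; ring B is the most easily oxidised part, so the resorcinol ring and the alkenes should be spared at 0 °C with a short contact time.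

## Compound list

1 | 2,3-dimethylhydroquinone | Cc1c(O)ccc(O)c1C | starting material
2 | 2,3-dibromo-5,6-dimethylhydroquinone | Cc1c(C)c(O)c(Br)c(Br)c1O | intermediate (not isolated)
3 | 2,3-dibromo-5,6-dimethyl-1,4-benzoquinone | CC1=C(C)C(=O)C(Br)=C(Br)C1=O | intermediate
4 | 2-bromo-3-methoxy-5,6-dimethyl-1,4-benzoquinone | COC1=C(Br)C(=O)C(C)=C(C)C1=O | intermediate
5 | methyl 2,4,6-trihydroxybenzoate | COC(=O)c1c(O)cc(O)cc1O | starting material
6 | methyl 2,4-bis(benzyloxy)-6-hydroxybenzoate | COC(=O)c1c(O)cc(OCc2ccccc2)cc1OCc1ccccc1 | intermediate
7 | methyl 2,4-bis(benzyloxy)-6-[(2-methoxy-4,5-dimethyl-3,6-dioxocyclohexa-1,4-dien-1-yl)oxy]benzoate | COC(=O)c1c(OCc2ccccc2)cc(OCc2ccccc2)cc1OC1=C(OC)C(=O)C(C)=C(C)C1=O | intermediate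
8 | methyl 2,4-bis(benzyloxy)-6-(2,5-dihydroxy-6-methoxy-3,4-dimethylphenoxy)benzoate | COC(=O)c1c(OCc2ccccc2)cc(OCc2ccccc2)cc1Oc1c(OC)c(O)c(C)c(C)c1O | intermediate (not isolated)
9 | methyl 2,4-bis(benzyloxy)-6-(2,3,6-trimethoxy-4,5-dimethylphenoxy)benzoate | COC(=O)c1c(OCc2ccccc2)cc(OCc2ccccc2)cc1Oc1c(OC)c(OC)c(C)c(C)c1OC | intermediate
10 | methyl 2,4-dihydroxy-6-(2,3,6-trimethoxy-4,5-dimethylphenoxy)benzoate | COC(=O)c1c(O)cc(O)cc1Oc1c(OC)c(OC)c(C)c(C)c1OC | intermediate (not isolated)
11 | methyl 2,4-diacetoxy-6-(2,3,6-trimethoxy-4,5-dimethylphenoxy)benzoate | COC(=O)c1c(OC(C)=O)cc(OC(C)=O)cc1Oc1c(OC)c(OC)c(C)c(C)c1OC | intermediate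
12 | methyl 2,4-diacetoxy-6-[3,4-bis(bromomethyl)-2,5,6-trimethoxyphenoxy]benzoate | COC(=O)c1c(OC(C)=O)cc(OC(C)=O)cc1Oc1c(OC)c(OC)c(CBr)c(CBr)c1OC | intermediate
13 | 2-methylprop-1-enylboronic acid pinacol ester | CC(C)=CB1OC(C)(C)C(C)(C)O1 | starting material
14 | methyl 2,4-diacetoxy-6-[2,3,6-trimethoxy-4,5-bis(3-methylbut-2-enyl)phenoxy]benzoate | COC(=O)c1c(OC(C)=O)cc(OC(C)=O)cc1Oc1c(OC)c(OC)c(CC=C(C)C)c(CC=C(C)C)c1OC | intermediate
15 | methyl 2,4-dihydroxy-6-[2,3,6-trimethoxy-4,5-bis(3-methylbut-2-enyl)phenoxy]benzoate | COC(=O)c1c(O)cc(O)cc1Oc1c(OC)c(OC)c(CC=C(C)C)c(CC=C(C)C)c1OC | intermediate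
16 | atrovirinone | COC(=O)c1c(O)cc(O)cc1OC1=C(OC)C(=O)C(CC=C(C)C)=C(CC=C(C)C)C1=O | target

## Step count and least certain steps

Total step count: 10. Longest linear sequence: 9 steps from 1 (steps 1, 2 and 4 to 10); step 3 prepares the ring A partner and joins at step 4.

Step 8 (key step). Most likely failure: after the first oxidative addition, palladium may induce 1,4-debromination of the ortho bis(bromomethyl) unit to an ortho-quinodimethane that oligomerises, or the benzyl groups may homocouple. The base may also strip an acetate, and the freed phenoxide is then alkylated by a benzylic bromide. Fallback: a base-free Stille coupling. Setting out from 12, tributyl(2-methylprop-1-enyl)stannane with Pd2(dba)3, AsPh3 and CuI in NMP at 50 °C would give 14 directly, so the route is rejoined at 14 and no new compound arises. Transfer from tin needs no base, which removes the acetate problem, and the CuI co-catalyst speeds transmetalation relative to the elimination.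

Step 4. Most likely failure: slow substitution, because the methoxy group has turned the bromoquinone into a vinylogous ester, so that C-arylation by the electron-rich phenoxide or base-induced decomposition of the quinone gets ahead. Fallback: the order of the two substitutions is inverted and the methoxy group is introduced on the arene.
- Setting out from 3 and 6, the more electrophilic 3 would take up the phenoxide of 6 (K2CO3, DMF, 0 °C) to give methyl 2,4-bis(benzyloxy)-6-[(2-bromo-4,5-dimethyl-3,6-dioxocyclohexa-1,4-dien-1-yl)oxy]benzoate F1.
- Reduction with Na2S2O4 would give methyl 2,4-bis(benzyloxy)-6-(2-bromo-3,6-dihydroxy-4,5-dimethylphenoxy)benzoate F2, and methylation (MeI, K2CO3, DMF) would give methyl 2,4-bis(benzyloxy)-6-(2-bromo-3,6-dimethoxy-4,5-dimethylphenoxy)benzoate F3.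
- An Ullmann-type methoxylation (CuI, NaOMe, MeOH/DMF, 100 °C) would replace the bromine by methoxy and rejoin the route at 9.

Step 7. Most likely failure: ionic attack of bromine on the tetra-oxygenated ring B, with ipso substitution and oxidative loss of a methyl ether, or bromination beyond the monobromide at each methyl group. Fallback: ring B is carried as its hydroquinone diacetate, which is much harder to oxidise and needs no oxidative demethylation at the end.
- Setting out from 7, reductive acetylation (Zn, Ac2O, pyridine) would give methyl 2,4-bis(benzyloxy)-6-(2,5-diacetoxy-6-methoxy-3,4-dimethylphenoxy)benzoate F4.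
- Hydrogenolysis (H2, Pd/C) would give methyl 2-(2,5-diacetoxy-6-methoxy-3,4-dimethylphenoxy)-4,6-dihydroxybenzoate F5, and acetylation would give methyl 2,4-diacetoxy-6-(2,5-diacetoxy-6-methoxy-3,4-dimethylphenoxy)benzoate F6.
- Radical bromination as in step 7 would give methyl 2,4-diacetoxy-6-[2,5-diacetoxy-3,4-bis(bromomethyl)-6-methoxyphenoxy]benzoate F7, and coupling with 13 as in step 8 would give methyl 2,4-diacetoxy-6-[2,5-diacetoxy-6-methoxy-3,4-bis(3-methylbut-2-enyl)phenoxy]benzoate F8.
- Methanolysis of all four acetates with K2CO3 in degassed MeOH under argon would give methyl 2-[2,5-dihydroxy-6-methoxy-3,4-bis(3-methylbut-2-enyl)phenoxy]-4,6-dihydroxybenzoate F9. After acidification with AcOH, so that the quinone never meets base, aqueous FeCl3 would oxidise it and the route is rejoined at 16.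

Step 10. Most likely failure: oxidation of the unprotected resorcinol ring A by tetravalent cerium in competition with ring B, giving coupled or over-oxidised material. Fallback: the oxidation is run while ring A is still acetylated, and the acetates are removed at the hydroquinone level.
- Setting out from 14, (NH4)2Ce(NO3)6 in MeCN/H2O would give methyl 2,4-diacetoxy-6-{[2-methoxy-4,5-bis(3-methylbut-2-enyl)-3,6-dioxocyclohexa-1,4-dien-1-yl]oxy}benzoate F10.
- Reduction with Na2S2O4 would give methyl 2,4-diacetoxy-6-[2,5-dihydroxy-6-methoxy-3,4-bis(3-methylbut-2-enyl)phenoxy]benzoate F11.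
- K2CO3 in degassed MeOH under argon would then give the tetrol F9 already described under step 7. Acidification and aqueous FeCl3 would reoxidise ring B and rejoin the route at 16.

## Further compounds

F0 | step 8 | none | none
F1 | step 4 | methyl 2,4-bis(benzyloxy)-6-[(2-bromo-4,5-dimethyl-3,6-dioxocyclohexa-1,4-dien-1-yl)oxy]benzoate | COC(=O)c1c(OCc2ccccc2)cc(OCc2ccccc2)cc1OC1=C(Br)C(=O)C(C)=C(C)C1=O
F2 | step 4 | methyl 2,4-bis(benzyloxy)-6-(2-bromo-3,6-dihydroxy-4,5-dimethylphenoxy)benzoate | COC(=O)c1c(OCc2ccccc2)cc(OCc2ccccc2)cc1Oc1c(Br)c(O)c(C)c(C)c1O
F3 | step 4 | methyl 2,4-bis(benzyloxy)-6-(2-bromo-3,6-dimethoxy-4,5-dimethylphenoxy)benzoate | COC(=O)c1c(OCc2ccccc2)cc(OCc2ccccc2)cc1Oc1c(Br)c(OC)c(C)c(C)c1OC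
F4 | step 7 | methyl 2,4-bis(benzyloxy)-6-(2,5-diacetoxy-6-methoxy-3,4-dimethylphenoxy)benzoate | COC(=O)c1c(OCc2ccccc2)cc(OCc2ccccc2)cc1Oc1c(OC)c(OC(C)=O)c(C)c(C)c1OC(C)=O
F5 | step 7 | methyl 2-(2,5-diacetoxy-6-methoxy-3,4-dimethylphenoxy)-4,6-dihydroxybenzoate | COC(=O)c1c(O)cc(O)cc1Oc1c(OC)c(OC(C)=O)c(C)c(C)c1OC(C)=O
F6 | step 7 | methyl 2,4-diacetoxy-6-(2,5-diacetoxy-6-methoxy-3,4-dimethylphenoxy)benzoate | COC(=O)c1c(OC(C)=O)cc(OC(C)=O)cc1Oc1c(OC)c(OC(C)=O)c(C)c(C)c1OC(C)=O
F7 | step 7 | methyl 2,4-diacetoxy-6-[2,5-diacetoxy-3,4-bis(bromomethyl)-6-methoxyphenoxy]benzoate | COC(=O)c1c(OC(C)=O)cc(OC(C)=O)cc1Oc1c(OC)c(OC(C)=O)c(CBr)c(CBr)c1OC(C)=O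
F8 | step 7 | methyl 2,4-diacetoxy-6-[2,5-diacetoxy-6-methoxy-3,4-bis(3-methylbut-2-enyl)phenoxy]benzoate | COC(=O)c1c(OC(C)=O)cc(OC(C)=O)cc1Oc1c(OC)c(OC(C)=O)c(CC=C(C)C)c(CC=C(C)C)c1OC(C)=O
F9 | step 7 | methyl 2-[2,5-dihydroxy-6-methoxy-3,4-bis(3-methylbut-2-enyl)phenoxy]-4,6-dihydroxybenzoate | COC(=O)c1c(O)cc(O)cc1Oc1c(OC)c(O)c(CC=C(C)C)c(CC=C(C)C)c1O
F10 | step 10 | methyl 2,4-diacetoxy-6-{[2-methoxy-4,5-bis(3-methylbut-2-enyl)-3,6-dioxocyclohexa-1,4-dien-1-yl]oxy}benzoate | COC(=O)c1c(OC(C)=O)cc(OC(C)=O)cc1OC1=C(OC)C(=O)C(CC=C(C)C)=C(CC=C(C)C)C1=O
F11 | step 10 | methyl 2,4-diacetoxy-6-[2,5-dihydroxy-6-methoxy-3,4-bis(3-methylbut-2-enyl)phenoxy]benzoate | COC(=O)c1c(OC(C)=O)cc(OC(C)=O)cc1Oc1c(OC)c(O)c(CC=C(C)C)c(CC=C(C)C)c1O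
A1 | alternative 1 | methyl 3-[2,3,6-trimethoxy-4,5-bis(3-methylbut-2-enyl)phenoxy]prop-2-ynoate | COC(=O)C#COc1c(OC)c(OC)c(CC=C(C)C)c(CC=C(C)C)c1OC
A2 | alternative 1 | 1-methoxy-1,3-bis(trimethylsilyloxy)buta-1,3-diene | COC(O[Si](C)(C)C)=CC(=C)O[Si](C)(C)C
A3 | alternative 1 | methyl 2,4-dihydroxy-6-[2,3,6-trimethoxy-4,5-bis(3-methylbut-2-enyl)phenoxy]benzoate | COC(=O)c1c(O)cc(O)cc1Oc1c(OC)c(OC)c(CC=C(C)C)c(CC=C(C)C)c1OC
A4 | alternative 1 | 2,3,6-trimethoxy-4,5-bis(3-methylbut-2-enyl)phenol | COc1c(O)c(OC)c(CC=C(C)C)c(CC=C(C)C)c1OC
A5 | alternative 2 | methyl 2-{2-methoxy-3,6-bis[(2-methylbut-3-en-2-yl)oxy]phenoxy}-4,6-bis(methoxymethoxy)benzoate | COC(=O)c1c(OCOC)cc(OCOC)cc1Oc1c(OC)c(OC(C)(C)C=C)ccc1OC(C)(C)C=C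
A6 | alternative 2 | methyl 2-[2,5-dihydroxy-6-methoxy-3,4-bis(3-methylbut-2-enyl)phenoxy]-4,6-bis(methoxymethoxy)benzoate | COC(=O)c1c(OCOC)cc(OCOC)cc1Oc1c(OC)c(O)c(CC=C(C)C)c(CC=C(C)C)c1O
A7 | alternative 3 | 3,5-bis(methoxymethoxy)-2-(trimethylsilyl)phenyl trifluoromethanesulfonate | COCOc1cc(OCOC)c([Si](C)(C)C)c(OS(=O)(=O)C(F)(F)F)c1
A8 | alternative 3 | 3,5-bis(methoxymethoxy)benzyne | COCOC1=CC(OCOC)=CC#C1
A9 | alternative 3 | methyl 2,4-bis(methoxymethoxy)-6-[2,3,6-trimethoxy-4,5-bis(3-methylbut-2-enyl)phenoxy]benzoate | COC(=O)c1c(OCOC)cc(OCOC)cc1Oc1c(OC)c(OC)c(CC=C(C)C)c(CC=C(C)C)c1OC
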